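**Plan**

- Retrosynthesis (germacrane numbering): the two silyl ethers and the C8–O ester bond are cut first. The fusion bond C6–C7 is then cut together with the lactone C12–O bond, which opens both the cyclodecene and the cis-fused α-methylene-γ-butyrolactone to an acyclic C6 enal carrying a 2-(bromomethyl)enoate. The chain is cut further at C7=C11 (Baylis–Hillman), C3–C4 (alkenyllithium) and C1–C2 (carboalumination/epoxide opening).
- Enabling feature: the array O–C6–C7–C11(=C13H2)–C12(=O)O straddles the C6–C7 bond common to the ten-membered ring and the five-membered lactone; this is the retron of a carbonyl allylation by a 2-(alkoxycarbonyl)allyl metal.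
- Forward order: the chain is built linearly from C7 to C6 from (S)-glycidol, acetylide, AlMe3, ethylene oxide, a (Z)-iodobutenyl ether and methyl acrylate. The ten-membered ring and then the lactone form in one operation. The separately made diester acid is attached to O8 last.
- Stereochemistry: C8 from glycidol; C3 by CBS reduction; C1/C10 by Shi epoxidation of the E-olefin; C6/C7 in the ring closure (chair transition state, relayed from C8); the side-chain centre by Evans hydroxymethylation. The Z-C4=C5 olefin comes from directed hydroalumination–iodination, the side-chain olefin from a Baylis–Hillman bromide.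

Key step: step 17

Remark: atoms are numbered as in germacrane (C1–C10 ring carbons, C11 lactone α-carbon, C12 carbonyl, C13 exocyclic methylene, C14 on C10, C15 on C4). The target lactone is cis-fused at C6/C7. The chiral starting materials and catalysts named are taken as commercial.

**Route**

Step 1
Reactants: 1 (S)-glycidol; 2 lithium acetylide–ethylenediamine complex (LiC≡CH·H2NCH2CH2NH2)
Product: 3 (2R)-pent-4-yne-1,2-diol
Conditions: 2 (3 equiv), DMSO, 15 °C → rt; aqueous work-up
Reagents that add atoms: none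
Why: Acetylide opening of the terminal epoxide at its unsubstituted carbon (SN2 epoxide alkynylation) leaves the C–O bond of the stereocentre untouched, so the future C8 carbinol is taken from the chiral pool with retention (the descriptor changes from S to R only through the priority rules).

Step 2
Reactants: 3 (2R)-pent-4-yne-1,2-diol
Product: 4 (4R)-4,5-bis(triethylsilyloxy)pent-1-yne
Conditions: Et3SiCl, imidazole, 4-(dimethylamino)pyridine (cat.), CH2Cl2, 0 °C → rt
Reagents that add atoms: chlorotriethylsilane, CC[Si](Cl)(CC)CC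
Why: Exhaustive silyl ether formation masks both hydroxyls as triethylsilyl ethers, which tolerate organoaluminium and organolithium reagents and can later be told apart because only the primary one is oxidised under Swern conditions.

Step 3
Reactants: 4 (4R)-4,5-bis(triethylsilyloxy)pent-1-yne; 5 ethylene oxide
Product: 8 (3E,6R)-4-methyl-6,7-bis(triethylsilyloxy)hept-3-en-1-ol, via alkenyldimethylalane 6 (not isolated), via lithium alkenylalanate 7 (not isolated)
Conditions: AlMe3, Cp2ZrCl2 (0.3 equiv), CH2Cl2, 0 °C → rt; evaporate; n-BuLi, hexane–THF, −30 °C; then 5, −30 → 0 °C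
Reagents that add atoms: trimethylaluminium, C[Al](C)C
Why: Negishi zirconium-catalysed carboalumination adds methyl and aluminium syn across the terminal alkyne (methyl to the internal carbon), and the derived alanate opens ethylene oxide with retention of olefin geometry, which fixes the E-trisubstituted C1=C10 double bond and adds C2–C3 in one flask.

Step 4
Reactants: 8 (3E,6R)-4-methyl-6,7-bis(triethylsilyloxy)hept-3-en-1-ol
Product: 9 (3E,6R)-4-methyl-6,7-bis(triethylsilyloxy)hept-3-enal
Conditions: Dess–Martin periodinane, pyridine, CH2Cl2, 0 °C → rt; used at once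
Reagents that add atoms: none
Why: Dess–Martin oxidation under buffered non-basic conditions should give the β,γ-unsaturated aldehyde without migration of the double bond into conjugation.

Step 5
Reactants: 10 but-2-yn-1-ol
Product: 12 (2Z)-3-iodobut-2-en-1-ol, via cyclic alkenylalanate 11 (not isolated)
Conditions: NaAlH2(OCH2CH2OMe)2, THF, 0 °C → rt; then I2, −78 → 0 °C
Reagents that add atoms: iodine, II
Why: Hydroxyl-directed trans-hydroalumination of the propargylic alcohol followed by iodinolysis with retention gives the (Z)-γ-iodo allylic alcohol, the source of the Z-C4=C5 geometry and of C15.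

Step 6
Reactants: 12 (2Z)-3-iodobut-2-en-1-ol
Product: 13 1-({[(2Z)-3-iodobut-2-en-1-yl]oxy}methyl)-4-methoxybenzene
Conditions: NaH, 4-methoxybenzyl chloride, Bu4NI (cat.), THF–DMF, 0 °C → rt
Reagents that add atoms: 4-methoxybenzyl chloride, COc1ccc(CCl)cc1
Why: Williamson etherification protects the primary allylic alcohol as a PMB ether, which tolerates tert-butyllithium and is later removed oxidatively without touching silyl ethers or an allylic bromide.

Step 7
Reactants: 13 1-({[(2Z)-3-iodobut-2-en-1-yl]oxy}methyl)-4-methoxybenzene; 9 (3E,6R)-4-methyl-6,7-bis(triethylsilyloxy)hept-3-enal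
Product: 15 (2Z,4RS,6E,9R)-1-(4-methoxybenzyloxy)-3,7-dimethyl-9,10-bis(triethylsilyloxy)deca-2,6-dien-4-ol, via alkenyllithium 14 (not isolated)
Conditions: 13 (1.3 equiv), t-BuLi (2.6 equiv), Et2O, −78 °C; then 9, −78 °C; H2O
Reagents that add atoms: none
Why: Iodine–lithium exchange proceeds with retention of olefin geometry and 1,2-addition of the alkenyllithium to the aldehyde forms the C3–C4 bond, the C3 epimer mixture being of no consequence because C3 is oxidised in the next step.

Step 8
Reactants: 15 (2Z,4RS,6E,9R)-1-(4-methoxybenzyloxy)-3,7-dimethyl-9,10-bis(triethylsilyloxy)deca-2,6-dien-4-ol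
Product: 16 (2Z,6E,9R)-1-(4-methoxybenzyloxy)-3,7-dimethyl-9,10-bis(triethylsilyloxy)deca-2,6-dien-4-one
Conditions: Dess–Martin periodinane, pyridine, CH2Cl2, 0 °C
Reagents that add atoms: none
Why: Dess–Martin oxidation of the allylic alcohol gives the Z-enone under neutral buffered conditions that should leave the Z geometry and the skipped C1=C10 olefin in place.

Step 9
Reactants: 16 (2Z,6E,9R)-1-(4-methoxybenzyloxy)-3,7-dimethyl-9,10-bis(triethylsilyloxy)deca-2,6-dien-4-one
Product: 17 (2Z,4S,6E,9R)-1-(4-methoxybenzyloxy)-3,7-dimethyl-9,10-bis(triethylsilyloxy)deca-2,6-dien-4-ol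
Conditions: (R)-1-methyl-3,3-diphenyltetrahydro-1H,3H-pyrrolo[1,2-c][1,3,2]oxazaborole ((R)-Me-CBS, 0.5 equiv), catecholborane, toluene, −78 °C
Reagents that add atoms: none
Why: In this Corey–Bakshi–Shibata reduction the oxazaborolidine distinguishes the α-branched alkenyl group (large) from the CH2 group (small), so the (R)-catalyst should deliver hydride to give the (S)-carbinol at C3 under reagent control.

Step 10
Reactants: 17 (2Z,4S,6E,9R)-1-(4-methoxybenzyloxy)-3,7-dimethyl-9,10-bis(triethylsilyloxy)deca-2,6-dien-4-ol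
Product: 18 (2Z,4S,6E,9R)-4-(tert-butyldimethylsilyloxy)-1-(4-methoxybenzyloxy)-3,7-dimethyl-9,10-bis(triethylsilyloxy)deca-2,6-diene
Conditions: t-BuMe2SiOTf, 2,6-lutidine, CH2Cl2, −78 °C
Reagents that add atoms: tert-butyldimethylsilyl trifluoromethanesulfonate, CC(C)(C)[Si](C)(C)OS(=O)(=O)C(F)(F)F
Why: Silylation with the silyl triflate protects the hindered allylic alcohol as a TBS ether that is more robust than the triethylsilyl ethers, which allows later selective cleavage at O8.

Step 11
Reactants: 18 (2Z,4S,6E,9R)-4-(tert-butyldimethylsilyloxy)-1-(4-methoxybenzyloxy)-3,7-dimethyl-9,10-bis(triethylsilyloxy)deca-2,6-diene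
Product: 19 (2Z,4S,6R,7R,9R)-4-(tert-butyldimethylsilyloxy)-6,7-epoxy-1-(4-methoxybenzyloxy)-3,7-dimethyl-9,10-bis(triethylsilyloxy)dec-2-ene
Conditions: 1,2:4,5-di-O-isopropylidene-β-D-erythro-2,3-hexodiulo-2,6-pyranose (Shi ketone, 0.3 equiv), Oxone (2KHSO5·KHSO4·K2SO4), K2CO3, Bu4NHSO4 (cat.), MeCN–CH2(OMe)2 / aq. Na2B4O7–Na2EDTA buffer (pH 10.5), 0 °C
Reagents that add atoms: potassium peroxymonosulfate (active component of Oxone), [K+].[O-]S(=O)(=O)OO
Why: Shi asymmetric epoxidation (chiral dioxirane, spiro transition state) should convert the E-trisubstituted C1=C10 olefin into the (1R,10R)-epoxide under reagent control, while the Z-C4=C5 olefin is deactivated by its two allylic C–O bonds and shielded by the neighbouring OTBS group.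

Step 12
Reactants: 19 (2Z,4S,6R,7R,9R)-4-(tert-butyldimethylsilyloxy)-6,7-epoxy-1-(4-methoxybenzyloxy)-3,7-dimethyl-9,10-bis(triethylsilyloxy)dec-2-ene
Product: 20 (2R,4R,5R,7S,8Z)-7-(tert-butyldimethylsilyloxy)-4,5-epoxy-10-(4-methoxybenzyloxy)-4,8-dimethyl-2-(triethylsilyloxy)dec-8-enal
Conditions: (COCl)2, DMSO, CH2Cl2, −78 → −40 °C; then Et3N, −78 → 0 °C
Reagents that add atoms: none
Why: Swern conditions cleave and oxidise a primary triethylsilyl ether directly to the aldehyde (selective oxidative desilylation) and should leave the secondary silyl ethers, the PMB ether and the epoxide untouched, the low temperature guarding C8 against epimerisation.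

Step 13
Reactants: 20 (2R,4R,5R,7S,8Z)-7-(tert-butyldimethylsilyloxy)-4,5-epoxy-10-(4-methoxybenzyloxy)-4,8-dimethyl-2-(triethylsilyloxy)dec-8-enal; 21 methyl acrylate
Product: 22 methyl (3RS,4R,6R,7R,9S,10Z)-9-(tert-butyldimethylsilyloxy)-6,7-epoxy-3-hydroxy-12-(4-methoxybenzyloxy)-6,10-dimethyl-2-methylidene-4-(triethylsilyloxy)dodec-10-enoate
Conditions: 21 (20 equiv, neat), 3-hydroxyquinuclidine (0.5 equiv), rt, 2–4 d
Reagents that add atoms: none
Why: The Morita–Baylis–Hillman reaction, which is accelerated by the α-silyloxy group of the aldehyde, installs C11–C13 as the acrylate, and the new carbinol centre at C7 is formed as a mixture that is erased in the next step.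

Step 14
Reactants: 22 methyl (3RS,4R,6R,7R,9S,10Z)-9-(tert-butyldimethylsilyloxy)-6,7-epoxy-3-hydroxy-12-(4-methoxybenzyloxy)-6,10-dimethyl-2-methylidene-4-(triethylsilyloxy)dodec-10-enoate
Product: 23 methyl (2Z,4R,6R,7R,9S,10Z)-2-(bromomethyl)-9-(tert-butyldimethylsilyloxy)-6,7-epoxy-12-(4-methoxybenzyloxy)-6,10-dimethyl-4-(triethylsilyloxy)dodeca-2,10-dienoate
Conditions: N-bromosuccinimide, Me2S, CH2Cl2, 0 °C; then 22, 0 °C → rt
Reagents that add atoms: N-bromosuccinimide, O=C1CCC(=O)N1Br
Why: Corey–Kim-type bromination with allylic transposition (SN2′ attack of bromide on the alkoxysulfonium salt) converts the Baylis–Hillman alcohol into the favoured (Z)-2-(bromomethyl)enoate in which C8 is cis to CH2Br.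

Step 15
Reactants: 23 methyl (2Z,4R,6R,7R,9S,10Z)-2-(bromomethyl)-9-(tert-butyldimethylsilyloxy)-6,7-epoxy-12-(4-methoxybenzyloxy)-6,10-dimethyl-4-(triethylsilyloxy)dodeca-2,10-dienoate
Product: 24 methyl (2Z,4R,6R,7R,9S,10Z)-2-(bromomethyl)-9-(tert-butyldimethylsilyloxy)-6,7-epoxy-12-hydroxy-6,10-dimethyl-4-(triethylsilyloxy)dodeca-2,10-dienoate
Conditions: DDQ, CH2Cl2–pH 7 phosphate buffer (10:1), 0 °C
Reagents that add atoms: none
Why: Oxidative cleavage of the PMB ether with DDQ under buffered conditions frees the primary allylic alcohol without affecting the silyl ethers, the epoxide or the allylic bromide.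

Step 16
Reactants: 24 methyl (2Z,4R,6R,7R,9S,10Z)-2-(bromomethyl)-9-(tert-butyldimethylsilyloxy)-6,7-epoxy-12-hydroxy-6,10-dimethyl-4-(triethylsilyloxy)dodeca-2,10-dienoate
Product: 25 methyl (2Z,4R,6R,7R,9S,10Z)-2-(bromomethyl)-9-(tert-butyldimethylsilyloxy)-6,7-epoxy-6,10-dimethyl-12-oxo-4-(triethylsilyloxy)dodeca-2,10-dienoate
Conditions: MnO2 (activated, excess), CH2Cl2, rt, dark
Reagents that add atoms: none
Why: Chemoselective MnO2 oxidation of the allylic alcohol gives the Z-enal under neutral conditions, the silyl ether at O3 preventing lactol formation and helping to preserve the Z geometry.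

Step 17
Reactants: 25 methyl (2Z,4R,6R,7R,9S,10Z)-2-(bromomethyl)-9-(tert-butyldimethylsilyloxy)-6,7-epoxy-6,10-dimethyl-12-oxo-4-(triethylsilyloxy)dodeca-2,10-dienoate
Product: 28 (1R,3S,6S,7S,8R,10R)-3-(tert-butyldimethylsilyloxy)-1,10-epoxy-8-(triethylsilyloxy)germacra-4Z,11(13)-dien-12,6-olide, via allylchromium dichloride 26 (not isolated), via hydroxy ester 27 (not isolated)
Conditions: CrCl2 (10 equiv), degassed DMF–THF (3:1), rt, slow addition of 25 (final 2 mM), 12 h; aq. NH4Cl; SiO2, CH2Cl2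
Reagents that add atoms: none
Why: Two equivalents of divalent chromium convert the allylic bromide into a nucleophilic allylchromium species that adds through its γ-carbon C7 to the C6 aldehyde in an intramolecular Nozaki–Hiyama–Kishi allylation, the reaction type known to close the ten-membered ring of germacranolides across C6–C7 and to give α-methylene-γ-butyrolactones from 2-(bromomethyl)acrylates. The carbocycle closes as a ten-membered ring by SE2′ addition to the carbonyl (exo with respect to C=O) through a six-membered chair transition state Cr–O–C6–C7–C11–C13, and the lactone then closes by 5-exo-trig attack of the C6 chromium alkoxide on the C12 methyl ester. C6 and C7 are set relative to each other by this chair: the Z-configured allyl unit places C8 pseudoaxial and the enal carbon C5 pseudoequatorial, which should give the syn adduct and hence the cis ring fusion of the target. The absolute sense is relayed from C8: H8 eclipses the allyl plane (1,3-allylic strain with C13H2), the C8–C9 bond carrying the tether lies anti to the forming bond and the silyloxy group sits outside, so that C7 bonds through its Re face to the Re face of the aldehyde, which is the C6/C7 configuration of the target (C7 is formally S only while O8 carries silicon). The step needs γ- over α-attack (inherent to the SE2′ mode), ring closure over oligomerisation (high dilution, with the Z-C4=C5 olefin and the trans-epoxide as turn elements), no 1,4-elimination across C13–C8 (O8 is a poor leaving silyl ether) and lactonisation at O6 only (O8 is silylated).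

Step 18
Reactants: 28 (1R,3S,6S,7S,8R,10R)-3-(tert-butyldimethylsilyloxy)-1,10-epoxy-8-(triethylsilyloxy)germacra-4Z,11(13)-dien-12,6-olide
Product: 29 (1R,3S,6S,7R,8R,10R)-3-(tert-butyldimethylsilyloxy)-1,10-epoxy-8-hydroxygermacra-4Z,11(13)-dien-12,6-olide
Conditions: HF·pyridine, pyridine, THF, 0 °C; aq. NaHCO3
Reagents that add atoms: none
Why: Buffered fluoride-mediated desilylation removes the secondary triethylsilyl ether much faster than the TBS ether and should unveil only the C8 hydroxyl.

Step 19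
Reactants: 30 (R)-4-benzyl-1,3-oxazolidin-2-one; 31 butanoyl chloride
Product: 32 (R)-4-benzyl-3-butanoyl-1,3-oxazolidin-2-one
Conditions: n-BuLi, THF, −78 °C; then 31, −78 → 0 °C
Reagents that add atoms: none
Why: N-Acylation of the lithiated Evans oxazolidinone with the acid chloride gives the imide needed for auxiliary-controlled enolate chemistry.

Step 20
Reactants: 32 (R)-4-benzyl-3-butanoyl-1,3-oxazolidin-2-one
Product: 34 (R)-4-benzyl-3-[(2S)-2-(hydroxymethyl)butanoyl]-1,3-oxazolidin-2-one, via titanium enolate 33 (not isolated)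
Conditions: TiCl4, i-Pr2NEt, CH2Cl2, 0 °C; then 1,3,5-trioxane, TiCl4, 0 °C
Reagents that add atoms: 1,3,5-trioxane, C1OCOCO1
Why: In this Evans titanium-enolate hydroxymethylation the chelated Z-enolate is attacked by the trioxane-derived oxocarbenium ion on the face opposite the benzyl group, which should set the (S)-configured α-carbon of the side chain.

Step 21
Reactants: 34 (R)-4-benzyl-3-[(2S)-2-(hydroxymethyl)butanoyl]-1,3-oxazolidin-2-one
Product: 35 (R)-4-benzyl-3-[(2S)-2-(tert-butyldimethylsilyloxymethyl)butanoyl]-1,3-oxazolidin-2-one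
Conditions: t-BuMe2SiCl, imidazole, DMF, rt
Reagents that add atoms: tert-butyldimethylsilyl chloride, CC(C)(C)[Si](C)(C)Cl
Why: Silyl ether formation protects the primary hydroxyl and blocks retro-aldol or lactonisation pathways during removal of the auxiliary.

Step 22
Reactants: 35 (R)-4-benzyl-3-[(2S)-2-(tert-butyldimethylsilyloxymethyl)butanoyl]-1,3-oxazolidin-2-one
Product: 36 (2S)-2-(tert-butyldimethylsilyloxymethyl)butanoic acid
Conditions: LiOH, H2O2, THF–H2O, 0 °C; Na2SO3; aq. HCl to pH 3
Reagents that add atoms: hydrogen peroxide, OO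
Why: Lithium hydroperoxide cleaves the exocyclic imide carbonyl selectively (Evans auxiliary removal) without epimerising the α-stereocentre and returns the auxiliary.

Step 23
Reactants: 37 tert-butyl acrylate; 38 acetaldehyde
Product: 39 tert-butyl 3-hydroxy-2-methylidenebutanoate (racemic)
Conditions: 1,4-diazabicyclo[2.2.2]octane (0.2 equiv), neat, rt, 7 d
Reagents that add atoms: none
Why: The Morita–Baylis–Hillman reaction joins the acrylate α-carbon to acetaldehyde, the carbinol centre being removed in the next step.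

Step 24
Reactants: 39 tert-butyl 3-hydroxy-2-methylidenebutanoate
Product: 40 tert-butyl (2Z)-2-(bromomethyl)but-2-enoate
Conditions: N-bromosuccinimide, Me2S, CH2Cl2, 0 °C → rt
Reagents that add atoms: N-bromosuccinimide, O=C1CCC(=O)N1Br
Why: The same transposing Corey–Kim-type bromination gives the bromide in which CH2Br is cis to the methyl group, so that the ester is trans to methyl as the side chain requires.

Step 25
Reactants: 36 (2S)-2-(tert-butyldimethylsilyloxymethyl)butanoic acid; 40 tert-butyl (2Z)-2-(bromomethyl)but-2-enoate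
Product: 41 tert-butyl (2E)-2-({[(2S)-2-(tert-butyldimethylsilyloxymethyl)butanoyl]oxy}methyl)but-2-enoate
Conditions: Cs2CO3 (0.55 equiv), DMF, 0 °C → rt
Reagents that add atoms: none
Why: SN2 O-alkylation of the cesium carboxylate at the primary allylic bromide proceeds without allylic transposition and therefore keeps the olefin geometry, which is E by the priority rules.

Step 26
Reactants: 41 tert-butyl (2E)-2-({[(2S)-2-(tert-butyldimethylsilyloxymethyl)butanoyl]oxy}methyl)but-2-enoate
Product: 43 (2E)-2-({[(2S)-2-(tert-butyldimethylsilyloxymethyl)butanoyl]oxy}methyl)but-2-enoic acid, via trimethylsilyl ester 42 (not isolated)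
Conditions: Me3SiOTf, 2,6-lutidine, CH2Cl2, 0 °C; aq. citric acid
Reagents that add atoms: none
Why: Silyl triflate-mediated cleavage of the tert-butyl ester (loss of isobutene via the silyl ester) unmasks the acid while the TBS ether and the other ester should remain.

Step 27
Reactants: 29 (1R,3S,6S,7R,8R,10R)-3-(tert-butyldimethylsilyloxy)-1,10-epoxy-8-hydroxygermacra-4Z,11(13)-dien-12,6-olide; 43 (2E)-2-({[(2S)-2-(tert-butyldimethylsilyloxymethyl)butanoyl]oxy}methyl)but-2-enoic acid
Product: 45 bis(tert-butyldimethylsilyl) ether of the target, via mixed anhydride 44 (not isolated)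
Conditions: 43, 2,4,6-Cl3C6H2COCl, Et3N, THF, rt; then 29, 4-(dimethylamino)pyridine, toluene, rt
Reagents that add atoms: none
Why: Yamaguchi esterification through the mixed anhydride acylates the secondary C8 hydroxyl with retention at C8, the β-methyl group and α-branching of the acid disfavouring conjugate attack of the pyridine catalyst on the acrylate.

Step 28
Reactants: 45 bis(tert-butyldimethylsilyl) ether of the target
Product: 46 target, (1R,3S,6S,7R,8R,10R)-1,10-epoxy-3-hydroxy-8-{[(2E)-2-({[(2S)-2-(hydroxymethyl)butanoyl]oxy}methyl)but-2-enoyl]oxy}germacra-4Z,11(13)-dien-12,6-olide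
Conditions: HF·pyridine, pyridine, THF, 0 °C → rt; aq. NaHCO3
Reagents that add atoms: none
Why: Global desilylation with buffered HF·pyridine should release the C3 and side-chain hydroxyls without opening the epoxide, adding to the α-methylene lactone or disturbing the allylic diester.

**Compound list**

1 | (S)-glycidol | OC[C@H]1CO1 | starting material
2 | lithium acetylide–ethylenediamine complex | [Li+].[C-]#C.NCCN | starting material
3 | (2R)-pent-4-yne-1,2-diol | C#CC[C@@H](O)CO | intermediate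
4 | (4R)-4,5-bis(triethylsilyloxy)pent-1-yne | C#CC[C@@H](O[Si](CC)(CC)CC)CO[Si](CC)(CC)CC | intermediate
5 | ethylene oxide | C1CO1 | starting material
6 | alkenyldimethylalane, dimethyl[(1E,4R)-2-methyl-4,5-bis(triethylsilyloxy)pent-1-en-1-yl]alumane (not isolated) | C[Al](C)/C=C(\C)C[C@@H](O[Si](CC)(CC)CC)CO[Si](CC)(CC)CC | intermediate
7 | lithium alkenylalanate, lithium butyl(dimethyl)[(1E,4R)-2-methyl-4,5-bis(triethylsilyloxy)pent-1-en-1-yl]aluminate (not isolated) | [Li+].CCCC[Al-](C)(C)/C=C(\C)C[C@@H](O[Si](CC)(CC)CC)CO[Si](CC)(CC)CC | intermediate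
8 | (3E,6R)-4-methyl-6,7-bis(triethylsilyloxy)hept-3-en-1-ol | OCC/C=C(\C)C[C@@H](O[Si](CC)(CC)CC)CO[Si](CC)(CC)CC | intermediate
9 | (3E,6R)-4-methyl-6,7-bis(triethylsilyloxy)hept-3-enal | O=CC/C=C(\C)C[C@@H](O[Si](CC)(CC)CC)CO[Si](CC)(CC)CC | intermediate
10 | but-2-yn-1-ol | CC#CCO | starting material
11 | cyclic alkenylalanate, sodium 2,2-bis(2-methoxyethoxy)-3-methyl-2,5-dihydro-1,2-oxaluminol-2-uide (not isolated) | [Na+].COCCO[Al-]1(OCCOC)OCC=C1C | intermediate
12 | (2Z)-3-iodobut-2-en-1-ol | C/C(I)=C/CO | intermediate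
13 | 1-({[(2Z)-3-iodobut-2-en-1-yl]oxy}methyl)-4-methoxybenzene | C/C(I)=C/COCc1ccc(OC)cc1 | intermediate
14 | alkenyllithium, [(2E)-4-(4-methoxybenzyloxy)but-2-en-2-yl]lithium (not isolated) | C/C([Li])=C/COCc1ccc(OC)cc1 | intermediate
15 | (2Z,4RS,6E,9R)-1-(4-methoxybenzyloxy)-3,7-dimethyl-9,10-bis(triethylsilyloxy)deca-2,6-dien-4-ol | COc1ccc(COC/C=C(/C)C(O)C/C=C(\C)C[C@@H](O[Si](CC)(CC)CC)CO[Si](CC)(CC)CC)cc1 | intermediate
16 | (2Z,6E,9R)-1-(4-methoxybenzyloxy)-3,7-dimethyl-9,10-bis(triethylsilyloxy)deca-2,6-dien-4-one | COc1ccc(COC/C=C(/C)C(=O)C/C=C(\C)C[C@@H](O[Si](CC)(CC)CC)CO[Si](CC)(CC)CC)cc1 | intermediate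
17 | (2Z,4S,6E,9R)-1-(4-methoxybenzyloxy)-3,7-dimethyl-9,10-bis(triethylsilyloxy)deca-2,6-dien-4-ol | COc1ccc(COC/C=C(/C)[C@@H](O)C/C=C(\C)C[C@@H](O[Si](CC)(CC)CC)CO[Si](CC)(CC)CC)cc1 | intermediate
18 | (2Z,4S,6E,9R)-4-(tert-butyldimethylsilyloxy)-1-(4-methoxybenzyloxy)-3,7-dimethyl-9,10-bis(triethylsilyloxy)deca-2,6-diene | COc1ccc(COC/C=C(/C)[C@@H](O[Si](C)(C)C(C)(C)C)C/C=C(\C)C[C@@H](O[Si](CC)(CC)CC)CO[Si](CC)(CC)CC)cc1 | intermediate
19 | (2Z,4S,6R,7R,9R)-4-(tert-butyldimethylsilyloxy)-6,7-epoxy-1-(4-methoxybenzyloxy)-3,7-dimethyl-9,10-bis(triethylsilyloxy)dec-2-ene | COc1ccc(COC/C=C(/C)[C@@H](O[Si](C)(C)C(C)(C)C)C[C@H]2O[C@]2(C)C[C@@H](O[Si](CC)(CC)CC)CO[Si](CC)(CC)CC)cc1 | intermediate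
20 | (2R,4R,5R,7S,8Z)-7-(tert-butyldimethylsilyloxy)-4,5-epoxy-10-(4-methoxybenzyloxy)-4,8-dimethyl-2-(triethylsilyloxy)dec-8-enal | COc1ccc(COC/C=C(/C)[C@@H](O[Si](C)(C)C(C)(C)C)C[C@H]2O[C@]2(C)C[C@@H](O[Si](CC)(CC)CC)C=O)cc1 | intermediate
21 | methyl acrylate | C=CC(=O)OC | starting material
22 | methyl (3RS,4R,6R,7R,9S,10Z)-9-(tert-butyldimethylsilyloxy)-6,7-epoxy-3-hydroxy-12-(4-methoxybenzyloxy)-6,10-dimethyl-2-methylidene-4-(triethylsilyloxy)dodec-10-enoate | COc1ccc(COC/C=C(/C)[C@@H](O[Si](C)(C)C(C)(C)C)C[C@H]2O[C@]2(C)C[C@@H](O[Si](CC)(CC)CC)C(O)C(=C)C(=O)OC)cc1 | intermediate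
23 | methyl (2Z,4R,6R,7R,9S,10Z)-2-(bromomethyl)-9-(tert-butyldimethylsilyloxy)-6,7-epoxy-12-(4-methoxybenzyloxy)-6,10-dimethyl-4-(triethylsilyloxy)dodeca-2,10-dienoate | COc1ccc(COC/C=C(/C)[C@@H](O[Si](C)(C)C(C)(C)C)C[C@H]2O[C@]2(C)C[C@@H](O[Si](CC)(CC)CC)/C=C(\CBr)C(=O)OC)cc1 | intermediate
24 | methyl (2Z,4R,6R,7R,9S,10Z)-2-(bromomethyl)-9-(tert-butyldimethylsilyloxy)-6,7-epoxy-12-hydroxy-6,10-dimethyl-4-(triethylsilyloxy)dodeca-2,10-dienoate | OC/C=C(/C)[C@@H](O[Si](C)(C)C(C)(C)C)C[C@H]1O[C@]1(C)C[C@@H](O[Si](CC)(CC)CC)/C=C(\CBr)C(=O)OC | intermediate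
25 | methyl (2Z,4R,6R,7R,9S,10Z)-2-(bromomethyl)-9-(tert-butyldimethylsilyloxy)-6,7-epoxy-6,10-dimethyl-12-oxo-4-(triethylsilyloxy)dodeca-2,10-dienoate | O=C/C=C(/C)[C@@H](O[Si](C)(C)C(C)(C)C)C[C@H]1O[C@]1(C)C[C@@H](O[Si](CC)(CC)CC)/C=C(\CBr)C(=O)OC | intermediate
26 | allylchromium dichloride derived from 25, chromium bound to C13 (not isolated) | O=C/C=C(/C)[C@@H](O[Si](C)(C)C(C)(C)C)C[C@H]1O[C@]1(C)C[C@@H](O[Si](CC)(CC)CC)/C=C(\C[Cr](Cl)Cl)C(=O)OC | intermediate
27 | hydroxy ester, methyl (1R,3S,6S,7S,8R,10R)-3-(tert-butyldimethylsilyloxy)-1,10-epoxy-6-hydroxy-8-(triethylsilyloxy)germacra-4Z,11(13)-dien-12-oate (not isolated) | O[C@H]1/C=C(/C)[C@@H](O[Si](C)(C)C(C)(C)C)C[C@H]2O[C@]2(C)C[C@@H](O[Si](CC)(CC)CC)[C@H]1C(=C)C(=O)OC | intermediate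
28 | (1R,3S,6S,7S,8R,10R)-3-(tert-butyldimethylsilyloxy)-1,10-epoxy-8-(triethylsilyloxy)germacra-4Z,11(13)-dien-12,6-olide (C7 formally S while O8 carries silicon; same spatial arrangement as in the target) | C=C1C(=O)O[C@H]2/C=C(/C)[C@@H](O[Si](C)(C)C(C)(C)C)C[C@H]3O[C@]3(C)C[C@@H](O[Si](CC)(CC)CC)[C@@H]12 | intermediate
29 | (1R,3S,6S,7R,8R,10R)-3-(tert-butyldimethylsilyloxy)-1,10-epoxy-8-hydroxygermacra-4Z,11(13)-dien-12,6-olide | C=C1C(=O)O[C@H]2/C=C(/C)[C@@H](O[Si](C)(C)C(C)(C)C)C[C@H]3O[C@]3(C)C[C@@H](O)[C@@H]12 | intermediate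
30 | (R)-4-benzyl-1,3-oxazolidin-2-one | O=C1N[C@H](Cc2ccccc2)CO1 | starting material
31 | butanoyl chloride | CCCC(Cl)=O | starting material
32 | (R)-4-benzyl-3-butanoyl-1,3-oxazolidin-2-one | CCCC(=O)N1[C@H](Cc2ccccc2)COC1=O | intermediate
33 | titanium enolate, trichlorotitanium (Z)-enolate of 32 (not isolated) | C/C=C(\O[Ti](Cl)(Cl)Cl)N1[C@H](Cc2ccccc2)COC1=O | intermediate
34 | (R)-4-benzyl-3-[(2S)-2-(hydroxymethyl)butanoyl]-1,3-oxazolidin-2-one | CC[C@@H](CO)C(=O)N1[C@H](Cc2ccccc2)COC1=O | intermediate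
35 | (R)-4-benzyl-3-[(2S)-2-(tert-butyldimethylsilyloxymethyl)butanoyl]-1,3-oxazolidin-2-one | CC[C@@H](CO[Si](C)(C)C(C)(C)C)C(=O)N1[C@H](Cc2ccccc2)COC1=O | intermediate
36 | (2S)-2-(tert-butyldimethylsilyloxymethyl)butanoic acid | CC[C@@H](CO[Si](C)(C)C(C)(C)C)C(O)=O | intermediate
37 | tert-butyl acrylate | C=CC(=O)OC(C)(C)C | starting material
38 | acetaldehyde | CC=O | starting material
39 | tert-butyl 3-hydroxy-2-methylidenebutanoate (racemic) | CC(O)C(=C)C(=O)OC(C)(C)C | intermediate
40 | tert-butyl (2Z)-2-(bromomethyl)but-2-enoate | C/C=C(\CBr)C(=O)OC(C)(C)C | intermediate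
41 | tert-butyl (2E)-2-({[(2S)-2-(tert-butyldimethylsilyloxymethyl)butanoyl]oxy}methyl)but-2-enoate | CC[C@@H](CO[Si](C)(C)C(C)(C)C)C(=O)OC/C(=C\C)C(=O)OC(C)(C)C | intermediate
42 | trimethylsilyl ester of 43 (not isolated) | CC[C@@H](CO[Si](C)(C)C(C)(C)C)C(=O)OC/C(=C\C)C(=O)O[Si](C)(C)C | intermediate
43 | (2E)-2-({[(2S)-2-(tert-butyldimethylsilyloxymethyl)butanoyl]oxy}methyl)but-2-enoic acid | CC[C@@H](CO[Si](C)(C)C(C)(C)C)C(=O)OC/C(=C\C)C(O)=O | intermediate
44 | mixed anhydride of 43 with 2,4,6-trichlorobenzoic acid (not isolated) | CC[C@@H](CO[Si](C)(C)C(C)(C)C)C(=O)OC/C(=C\C)C(=O)OC(=O)c1c(Cl)cc(Cl)cc1Cl | intermediate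
45 | bis(tert-butyldimethylsilyl) ether of the target (silyl on O3 and on the side-chain primary oxygen) | C=C1C(=O)O[C@H]2/C=C(/C)[C@@H](O[Si](C)(C)C(C)(C)C)C[C@H]3O[C@]3(C)C[C@@H](OC(=O)/C(=C/C)COC(=O)[C@@H](CC)CO[Si](C)(C)C(C)(C)C)[C@@H]12 | intermediate
46 | (1R,3S,6S,7R,8R,10R)-1,10-epoxy-3-hydroxy-8-{[(2E)-2-({[(2S)-2-(hydroxymethyl)butanoyl]oxy}methyl)but-2-enoyl]oxy}germacra-4Z,11(13)-dien-12,6-olide | C=C1C(=O)O[C@H]2/C=C(/C)[C@@H](O)C[C@H]3O[C@]3(C)C[C@@H](OC(=O)/C(=C/C)COC(=O)[C@@H](CC)CO)[C@@H]12 | target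

**Count and risks**

Total step count: 28. Longest linear sequence: 18 steps (1–4, 7–18, 27, 28).

Steps most likely to fail:

Step 17. The open-chain allylchromium may add with insufficient discrimination between the two faces of C7, or through its E-configured allyl form, which would give C6/C7-epimeric or trans-fused lactones; intermolecular coupling may also compete with ring closure. The fallback replaces the chromium reaction by an intramolecular allylboration through a closed transition state. It sets out from 22. Acetylation (Ac2O, pyridine, 4-(dimethylamino)pyridine) should give the allylic acetate F1. SN2′ Hosomi–Miyaura borylation (B2pin2, CuCl, LiCl, KOAc, DMF) should give the 2-(methoxycarbonyl)allyl pinacolboronate F2, with boron on C13 and C8 cis to the CH2B group. DDQ and then MnO2, as in steps 15 and 16, should give the allylic alcohol F3 and the enal F4; the ester-deactivated allylboronate is not expected to add at room temperature. Heating F4 in toluene at high dilution should close the ten-membered ring through a rigid chair to the O-boryl hydroxy ester F5, which should lactonise on mild acidic work-up to 28, where the route is rejoined.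

Step 13. Conversion may be slow, and the long exposure to the amine may epimerise C8 or eliminate the β-silyloxy group. The fallback uses a preformed vinyl nucleophile instead of amine catalysis and sets out from 20. Hydroalumination of methyl propiolate with i-Bu2AlH in THF–HMPA at 0 °C should give [1-(methoxycarbonyl)vinyl]diisobutylalane F6. Its addition to 20 at 0 °C (vinylalumination) should give the same allylic alcohol 22 within minutes and without base, where the route is rejoined.

Step 7. The basic alkenyllithium may deprotonate the doubly activated C2–H of aldehyde 9, with loss of material and migration of the C1=C10 double bond into conjugation. The fallback changes the electrophile to a non-enolising acyl donor and sets out from 9. Pinnick oxidation (NaClO2, NaH2PO4, 2-methylbut-2-ene, t-BuOH–H2O) should give the acid F7. Amide coupling (MeNHOMe·HCl, EDC·HCl, N-methylmorpholine, CH2Cl2) should give the Weinreb amide F8. Addition of 14 to F8 at −78 °C should give enone 16 directly, where the route is rejoined with steps 7 and 8 bypassed.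

**Further compounds**

F1 | step 17 | methyl (3RS,4R,6R,7R,9S,10Z)-3-acetoxy-9-(tert-butyldimethylsilyloxy)-6,7-epoxy-12-(4-methoxybenzyloxy)-6,10-dimethyl-2-methylidene-4-(triethylsilyloxy)dodec-10-enoate | COc1ccc(COC/C=C(/C)[C@@H](O[Si](C)(C)C(C)(C)C)C[C@H]2O[C@]2(C)C[C@@H](O[Si](CC)(CC)CC)C(OC(C)=O)C(=C)C(=O)OC)cc1
F2 | step 17 | methyl (2E,4R,6R,7R,9S,10Z)-9-(tert-butyldimethylsilyloxy)-6,7-epoxy-12-(4-methoxybenzyloxy)-6,10-dimethyl-2-[(4,4,5,5-tetramethyl-1,3,2-dioxaborolan-2-yl)methyl]-4-(triethylsilyloxy)dodeca-2,10-dienoate | COc1ccc(COC/C=C(/C)[C@@H](O[Si](C)(C)C(C)(C)C)C[C@H]2O[C@]2(C)C[C@@H](O[Si](CC)(CC)CC)/C=C(\CB3OC(C)(C)C(C)(C)O3)C(=O)OC)cc1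
F3 | step 17 | methyl (2E,4R,6R,7R,9S,10Z)-9-(tert-butyldimethylsilyloxy)-6,7-epoxy-12-hydroxy-6,10-dimethyl-2-[(4,4,5,5-tetramethyl-1,3,2-dioxaborolan-2-yl)methyl]-4-(triethylsilyloxy)dodeca-2,10-dienoate | OC/C=C(/C)[C@@H](O[Si](C)(C)C(C)(C)C)C[C@H]1O[C@]1(C)C[C@@H](O[Si](CC)(CC)CC)/C=C(\CB2OC(C)(C)C(C)(C)O2)C(=O)OC
F4 | step 17 | methyl (2E,4R,6R,7R,9S,10Z)-9-(tert-butyldimethylsilyloxy)-6,7-epoxy-6,10-dimethyl-12-oxo-2-[(4,4,5,5-tetramethyl-1,3,2-dioxaborolan-2-yl)methyl]-4-(triethylsilyloxy)dodeca-2,10-dienoate | O=C/C=C(/C)[C@@H](O[Si](C)(C)C(C)(C)C)C[C@H]1O[C@]1(C)C[C@@H](O[Si](CC)(CC)CC)/C=C(\CB2OC(C)(C)C(C)(C)O2)C(=O)OC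
F5 | step 17 | O6-(4,4,5,5-tetramethyl-1,3,2-dioxaborolan-2-yl) derivative of hydroxy ester 27 | CC1(C)OB(O[C@H]2/C=C(/C)[C@@H](O[Si](C)(C)C(C)(C)C)C[C@H]3O[C@]3(C)C[C@@H](O[Si](CC)(CC)CC)[C@H]2C(=C)C(=O)OC)OC1(C)C
F6 | step 13 | [1-(methoxycarbonyl)vinyl]diisobutylalane | C=C([Al](CC(C)C)CC(C)C)C(=O)OC
F7 | step 7 | (3E,6R)-4-methyl-6,7-bis(triethylsilyloxy)hept-3-enoic acid | OC(=O)C/C=C(\C)C[C@@H](O[Si](CC)(CC)CC)CO[Si](CC)(CC)CC
F8 | step 7 | (3E,6R)-N-methoxy-N,4-dimethyl-6,7-bis(triethylsilyloxy)hept-3-enamide | CON(C)C(=O)C/C=C(\C)C[C@@H](O[Si](CC)(CC)CC)CO[Si](CC)(CC)CC
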